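If every mole of substrate charged must land in some account, the readings of the west and north-west runs can be booked account by account before anything is said about the route. Substrate is the limiting reagent in elm and ash, because its charge of 0.30 M stands below both reagent charges.

| flask | substrate | reagent | remark | time |
|---|---|---|---|---|
| west | 0.30 M | 0.22 M | run made earlier |  |
| north-west | 0.30 M | 0.45 M | run made earlier |  |
| elm | 0.30 M | 0.390 M |  | 2.0 h |
| ash | 0.30 M | 0.600 M |  | 8.0 h |

| run | time / min | product / % | substrate / % |
|---|---|---|---|
| west | 5.00 | 2.3 | 88.2 |
| west | 8.00 | 2.1 | 84.2 |
| west | 12.0 | 2.9 | 75.8 |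
| west | 20.0 | 5.6 | 65.3 |
| west | 40.0 | 6.2 | 40.1 |
| west | 60.0 | 9.6 | 28.1 |
| north-west | 5.00 | 3.1 | 86.7 |
| north-west | 8.00 | 3.5 | 79.6 |
| north-west | 12.0 | 5.5 | 72.7 |
| north-west | 20.0 | 9.0 | 57.5 |
| north-west | 40.0 | 13.5 | 34.1 |
| north-west | 60.0 | 17.0 | 20.4 |

(standard deviation of a reading: 1 percentage point)

- a reading or a percentage of product counts all its forms, free or not
- a reading of substrate is of its free form alone

* which one finishes higher in amount of product, in percent of the substrate charged ("neither" within 2 percentage points) (elm / ash / neither)
* amount of product at the end, in percent of the substrate charged, elm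
* amount of product at the end, in percent of the substrate charged, ash

The west run closes at 60.0 min with 28.1% of the substrate free, 9.6% in product and 62.3% in an unseen account. The north-west run closes at 60.0 min with 20.4%, 17.0% and 62.6%.

Take as a rule that product gains in proportion to c(reagent), while the unseen account gains independently of it. Then c(reagent) times unseen over product gives 1.43 M from the west run and 1.66 M from the north-west run, both read from readings scattered by 1 percentage point. Their mean, 1.54 M, is the balance concentration, the c(reagent) at which both accounts gain equally.

The share of consumed substrate booked to product is then c(reagent) over c(reagent) plus that balance, taken at the charge: 20.2% for elm and 28.0% for ash. The west decay, carried over as first order, is reckoned to leave 7.90% free in elm at 2.0 h, so this reckoning books 18.6% there. For ash it reckons hardly any free, so it books 28.0%.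

The forecast, holding that “Most of the loss is not product”, says ash, with 19.5% for elm (17% to 23%) and 28% for ash (24% to 36%). Its elm figure stands above the reckoning here.

The flask gives 18.9% in elm and 30.0% in ash, so ash finishes higher. Of the unseen account at the end of ash, 29.0% stands as intermediate A and 40.0% as intermediate B.

    substrate → intermediate A (k = 2.81 × 10⁻⁴ s⁻¹)
    substrate + reagent → product (k = 2.37 × 10⁻⁴ M⁻¹ s⁻¹)
    substrate + product ⇌ idle adduct, settled at all times (K = 26.0 M⁻¹)
    reagent + intermediate A ⇌ intermediate B (K = 3.59 M⁻¹, k = 4.25 × 10⁻⁴ M⁻¹ s⁻¹)

Read back from ash at a conversion of 99.7%, with c(reagent) taken at its charge, the balance concentration is 1.39 M, against 1.54 M from the earlier runs.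

A neighbour of elm charged with 1.6 M of reagent, same time, gets from that balance a share of consumed substrate of 51.0%. Computed, that neighbour holds 48.0% of the substrate charged as product, all its forms counted, with 3.6% of the substrate still free.

The numbers in the tables come from a simulation with made-up constants; the scatter is artificial.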